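**Plan**

- Retrosynthesis: the enone is cut first at the C(=O)–Cα bond, as a formal addition of the aldehyde C–H of 2,4-dihydroxy-3-prenylbenzaldehyde across the terminal alkyne of a 5-ethynyl-dihydrobenzofuran diol. The alkyne half is then cut at O1–C2 of the dihydrofuran (phenoxide + epoxide), at the epoxide oxygen (allylic alcohol), at the carbinol C–C bond (aryl aldehyde + isobutenylzinc) and at the aryl–alkyne bond. The aldehyde half is cut at the formyl and prenyl C–C bonds (two directed lithiations of resorcinol bis-MOM ether).
- Forward: both benzene rings are bought (5-iodosalicylaldehyde, resorcinol); the dihydrofuran is the only ring made (5-exo-tet epoxide opening, step 5); the two unprotected halves are joined last.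
- Enabling feature: the free 2'-OH on ring A, ortho to the carbonyl carbon. O2'–C2'–C1'–C(=O) closes with rhodium a five-membered acyl–rhodium phenoxide chelate, so the aldehyde C–H can be added across the alkyne without decarbonylation and without protecting groups.
- Stereochemistry: C3 from a (−)-MIB-catalysed alkenylzinc addition (S carbinol); C2 from hydroxyl-directed, A(1,3)-controlled epoxidation (threo) and SN2 inversion on ring closure, giving trans-(2R,3R); the E alkene from syn addition of H and acyl.

Key step: step 10

Remark: the MOM groups are removed before the fragment union because the benzylic 3-OH of the dihydrobenzofuran would be expected to eliminate to the benzofuran under acid; the last step is therefore run on unprotected partners.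

**Route**

Step 1
Reactants: 1 5-iodosalicylaldehyde (2-hydroxy-5-iodobenzaldehyde); 2 ethynyl(trimethyl)silane
Product: 3 2-hydroxy-5-[(trimethylsilyl)ethynyl]benzaldehyde
Conditions: PdCl2(PPh3)2 (cat.), CuI (cat.), Et3N, THF, rt to 40 °C
Reagents that add atoms: none
Why: Sonogashira coupling of an aryl iodide runs under mild conditions and tolerates the free phenol and the aldehyde, as is usual for 5-halosalicylaldehydes.

Step 2
Reactants: 3 2-hydroxy-5-[(trimethylsilyl)ethynyl]benzaldehyde
Product: 4 2-[(triisopropylsilyl)oxy]-5-[(trimethylsilyl)ethynyl]benzaldehyde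
Conditions: TIPSCl, imidazole, DMAP (cat.), DMF, rt
Reagents that add atoms: chlorotri(propan-2-yl)silane (TIPSCl), CC(C)[Si](Cl)(C(C)C)C(C)C
Why: Standard silylation masks the acidic phenol for the organozinc addition with a bulky group that resists O-to-O migration and is later removed by fluoride to release the nucleophilic phenoxide.

Step 3
Reactants: 4 2-[(triisopropylsilyl)oxy]-5-[(trimethylsilyl)ethynyl]benzaldehyde; 5 1-bromo-2-methylprop-1-ene
Product: 8 (1S)-3-methyl-1-{2-[(triisopropylsilyl)oxy]-5-[(trimethylsilyl)ethynyl]phenyl}but-2-en-1-ol, via (2-methylprop-1-enyl)lithium 6 (not isolated), via bis(2-methylprop-1-enyl)zinc 7 (not isolated)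
Conditions: 5, t-BuLi, Et2O, −78 °C; ZnBr2; TEEDA, (−)-MIB (5 mol %), then 4, toluene, 0 °C; aq. NH4Cl
Reagents that add atoms: none
Why: Catalytic asymmetric alkenylzinc addition to an aromatic aldehyde (Noyori-type amino-alkoxide zinc catalysis in the Oppolzer/Walsh alkenyl variant, with the diamine sequestering lithium halide) should deliver the alkenyl group to the Si face as in (−)-DAIB/(−)-MIB dialkylzinc additions, which sets the S carbinol (the future C3).

Step 4
Reactants: 8 (1S)-3-methyl-1-{2-[(triisopropylsilyl)oxy]-5-[(trimethylsilyl)ethynyl]phenyl}but-2-en-1-ol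
Product: 9 (R)-[(2S)-3,3-dimethyloxiran-2-yl]{2-[(triisopropylsilyl)oxy]-5-[(trimethylsilyl)ethynyl]phenyl}methanol
Conditions: mCPBA, NaHCO3, CH2Cl2, 0 °C
Reagents that add atoms: 3-chloroperoxybenzoic acid (mCPBA), O=C(OO)c1cccc(Cl)c1
Why: Hydroxyl-directed peracid epoxidation (Henbest) of the electron-rich trisubstituted alkene, in which A(1,3) strain with the Z-methyl holds the carbinol C–H in the alkene plane so that the hydrogen-bonded peracid attacks the face syn to the OH, should give the threo epoxy alcohol (new epoxide carbon S), with the buffer protecting the benzylic–allylic alcohol and the silylalkyne left untouched.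

Step 5
Reactants: 9 (R)-[(2S)-3,3-dimethyloxiran-2-yl]{2-[(triisopropylsilyl)oxy]-5-[(trimethylsilyl)ethynyl]phenyl}methanol
Product: 11 (2R,3R)-5-ethynyl-2-(2-hydroxypropan-2-yl)-2,3-dihydro-1-benzofuran-3-ol, via desilylated phenoxide epoxy alcohol 10 (not isolated)
Conditions: TBAF (3 equiv), THF, 0 °C to rt; aq. NH4Cl
Reagents that add atoms: none
Why: Fluoride cleaves the aryl silyl ether and the alkynyl silane, and the liberated phenoxide opens the epoxide by 5-exo-tet SN2 attack at the secondary carbon (favoured over 6-endo attack at the tertiary carbon under basic conditions) with inversion at C2, which converts the threo epoxy alcohol into the trans-(2R,3R) diol.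

Step 6
Reactants: 12 resorcinol
Product: 13 1,3-bis(methoxymethoxy)benzene
Conditions: MOMCl, iPr2NEt, CH2Cl2, 0 °C to rt
Reagents that add atoms: chloromethyl methyl ether (MOMCl), COCCl
Why: Routine O-alkylation gives the bis-MOM ether, whose two acetal oxygens direct the lithiations that follow.

Step 7
Reactants: 13 1,3-bis(methoxymethoxy)benzene; 14 1-bromo-3-methylbut-2-ene (prenyl bromide)
Product: 16 1,3-bis(methoxymethoxy)-2-(3-methylbut-2-en-1-yl)benzene, via 2-lithio-1,3-bis(methoxymethoxy)benzene 15 (not isolated)
Conditions: n-BuLi, THF, 0 °C to rt; CuI (cat.), 14, −78 °C to rt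
Reagents that add atoms: none
Why: Directed ortho-metalation occurs at C2 between the two OMOM groups, and copper-assisted SN2 allylation of the aryllithium with prenyl bromide gives the linear prenyl arene.

Step 8
Reactants: 16 1,3-bis(methoxymethoxy)-2-(3-methylbut-2-en-1-yl)benzene
Product: 18 2,4-bis(methoxymethoxy)-3-(3-methylbut-2-en-1-yl)benzaldehyde, via C4-lithiated bis-MOM prenylarene 17 (not isolated)
Conditions: n-BuLi, TMEDA, THF, −20 to 0 °C; DMF, −78 °C to rt; aq. NH4Cl
Reagents that add atoms: N,N-dimethylformamide (DMF), CN(C)C=O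
Why: With C2 blocked, a second OMOM-directed ortho-lithiation takes place at C4 and formylation with DMF (Bouveault-type) places the aldehyde next to one OMOM and para to nothing else, fixing the 2,4-dioxygenated-3-prenyl pattern.

Step 9
Reactants: 18 2,4-bis(methoxymethoxy)-3-(3-methylbut-2-en-1-yl)benzaldehyde
Product: 19 2,4-dihydroxy-3-(3-methylbut-2-en-1-yl)benzaldehyde
Conditions: 3 M HCl, MeOH, rt
Reagents that add atoms: none
Why: Acid-catalysed acetal exchange with methanol removes both aryl MOM ethers at room temperature, conditions used routinely for prenylated phenolic carbonyl compounds without hydration of the prenyl group or chroman formation.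

Step 10
Reactants: 19 2,4-dihydroxy-3-(3-methylbut-2-en-1-yl)benzaldehyde; 11 (2R,3R)-5-ethynyl-2-(2-hydroxypropan-2-yl)-2,3-dihydro-1-benzofuran-3-ol
Product: 20 paratocarpin G, (E)-1-[2,4-dihydroxy-3-(3-methylbut-2-en-1-yl)phenyl]-3-[(2R,3R)-3-hydroxy-2-(2-hydroxypropan-2-yl)-2,3-dihydro-1-benzofuran-5-yl]prop-2-en-1-one
Conditions: [Rh(cod)Cl]2 (2.5 mol %), dppf (5 mol %), Na2CO3 (10 mol %), toluene/1,4-dioxane, 80 °C, Ar
Reagents that add atoms: none
Why: Base-assisted binding of the 2-OH of 19 to Rh(I) and oxidative addition of the aldehyde C–H bond give a five-membered acyl(hydrido)rhodium(III) phenoxide chelate (Rh–O–C2–C1–C(acyl)) that is held against decarbonylation; the terminal alkyne of 11 then inserts syn into Rh–H with rhodium at the unhindered terminal carbon, and C–C reductive elimination forms the C(=O)–Cα bond and releases the enone and the catalyst. The closest known reaction type is the rhodium-catalysed, chelation-assisted intermolecular hydroacylation of alkynes with salicylaldehydes to 2-alkenoylphenols. No ring of the target is closed (the rhodacycle is transient) and no stereocentre is formed; the E geometry follows from syn addition of H and acyl across the triple bond, and the two stereocentres of 11 are not touched under these non-acidic conditions. The step needs linear over branched regioselectivity, which the steric demand of the aryl substituent against the dppf-bound acylrhodium centre should secure, and chemoselectivity for the alkyne over the prenyl group, which follows because a trisubstituted alkene does not insert. The free 4-OH and the diol are spectators, only catalytic carbonate is present so oxa-Michael closure of the 2'-hydroxychalcone to a flavanone is not promoted, and the addition is atom-economic with nothing to deprotect afterwards.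

**Compound list**

1 | 5-iodosalicylaldehyde (2-hydroxy-5-iodobenzaldehyde) | O=Cc1cc(I)ccc1O | starting material
2 | ethynyl(trimethyl)silane | C#C[Si](C)(C)C | starting material
3 | 2-hydroxy-5-[(trimethylsilyl)ethynyl]benzaldehyde | O=Cc1cc(C#C[Si](C)(C)C)ccc1O | intermediate
4 | 2-[(triisopropylsilyl)oxy]-5-[(trimethylsilyl)ethynyl]benzaldehyde | O=Cc1cc(C#C[Si](C)(C)C)ccc1O[Si](C(C)C)(C(C)C)C(C)C | intermediate
5 | 1-bromo-2-methylprop-1-ene | CC(C)=CBr | starting material
6 | (2-methylprop-1-enyl)lithium | [Li]C=C(C)C | intermediate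
7 | bis(2-methylprop-1-enyl)zinc | CC(C)=C[Zn]C=C(C)C | intermediate
8 | (1S)-3-methyl-1-{2-[(triisopropylsilyl)oxy]-5-[(trimethylsilyl)ethynyl]phenyl}but-2-en-1-ol | CC(C)=C[C@H](O)c1cc(C#C[Si](C)(C)C)ccc1O[Si](C(C)C)(C(C)C)C(C)C | intermediate
9 | (R)-[(2S)-3,3-dimethyloxiran-2-yl]{2-[(triisopropylsilyl)oxy]-5-[(trimethylsilyl)ethynyl]phenyl}methanol (threo) | O[C@@H]([C@@H]1OC1(C)C)c1cc(C#C[Si](C)(C)C)ccc1O[Si](C(C)C)(C(C)C)C(C)C | intermediate
10 | (R)-[(2S)-3,3-dimethyloxiran-2-yl](5-ethynyl-2-hydroxyphenyl)methanol, present as its phenoxide (drawn as the phenol) | O[C@@H]([C@@H]1OC1(C)C)c1cc(C#C)ccc1O | intermediate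
11 | (2R,3R)-5-ethynyl-2-(2-hydroxypropan-2-yl)-2,3-dihydro-1-benzofuran-3-ol (trans) | C#Cc1ccc2c(c1)[C@@H](O)[C@H](C(C)(C)O)O2 | intermediate
12 | resorcinol | Oc1cccc(O)c1 | starting material
13 | 1,3-bis(methoxymethoxy)benzene | COCOc1cccc(OCOC)c1 | intermediate
14 | 1-bromo-3-methylbut-2-ene (prenyl bromide) | CC(C)=CCBr | starting material
15 | 2-lithio-1,3-bis(methoxymethoxy)benzene | [Li]c1c(OCOC)cccc1OCOC | intermediate
16 | 1,3-bis(methoxymethoxy)-2-(3-methylbut-2-en-1-yl)benzene | COCOc1cccc(OCOC)c1CC=C(C)C | intermediate
17 | [2,4-bis(methoxymethoxy)-3-(3-methylbut-2-en-1-yl)phenyl]lithium | [Li]c1ccc(OCOC)c(CC=C(C)C)c1OCOC | intermediate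
18 | 2,4-bis(methoxymethoxy)-3-(3-methylbut-2-en-1-yl)benzaldehyde | O=Cc1ccc(OCOC)c(CC=C(C)C)c1OCOC | intermediate
19 | 2,4-dihydroxy-3-(3-methylbut-2-en-1-yl)benzaldehyde | O=Cc1ccc(O)c(CC=C(C)C)c1O | intermediate
20 | paratocarpin G | CC(C)=CCc1c(O)ccc(C(=O)/C=C/c2ccc3c(c2)[C@@H](O)[C@H](C(C)(C)O)O3)c1O | target

**Count and risks**

Total steps: 10. Longest linear sequence: 6 steps (steps 1 to 5, then step 10); the aldehyde branch is 4 steps (6 to 9) before the union.

Steps most likely to fail:

1. Step 10. The Rh–H insertion may proceed with the opposite regiochemistry (branched 1,1-disubstituted enone), and alkyne oligomerisation, isomerisation of the prenyl double bond by Rh–H, or catalyst sequestration by the free phenols may compete. The fallback sets out from 11 and 19 and returns at 20, using an alkenylmetal addition and oxidation instead of hydroacylation. 11 is silylated (TESOTf, 2,6-lutidine) to the bis(triethylsilyl) ether F1, and 19 (TBSCl, imidazole) to the bis(tert-butyldimethylsilyl) ether F2. Hydrozirconation of F1 with Cp2Zr(H)Cl gives the (E)-alkenyl(chloro)zirconocene F3, which is not isolated and is added to F2 under ZnBr2 catalysis (or after transmetalation with Me2Zn) to give the allylic alcohol F4, whose new carbinol configuration is irrelevant. MnO2 oxidation gives the silyl-protected chalcone F5, and buffered fluoride (TBAF/AcOH or HF·pyridine) removes the four silyl groups to give 20 without acid strong enough to ionise the benzylic alcohol.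

2. Step 3. The enantioselectivity may be eroded by a salt-promoted uncatalysed background addition, or transfer of the hindered trisubstituted alkenyl group to the ortho-silyloxy aldehyde may be sluggish. The fallback sets out from 4 and returns at 8, replacing asymmetric addition by resolution. Addition of commercial (2-methylprop-1-enyl)magnesium bromide to 4 (THF, −78 °C) gives the racemic allylic alcohol F6. Sharpless kinetic resolution (Ti(OiPr)4, L-(+)-DIPT, TBHP, 4 Å MS, CH2Cl2, −20 °C, run beyond half conversion because the Z-methyl lowers the rate ratio) should epoxidise the R enantiomer to the erythro epoxy alcohol F7 and leave (S)-8, which is separated by chromatography.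

3. Step 8. Lateral deprotonation of the benzylic–allylic CH2 of the prenyl group, which is flanked by two OMOM groups, may compete with ring lithiation and lead to chain-functionalised or double-bond-isomerised material. The fallback sets out from 16 and returns at 19, bypassing steps 8 and 9 by an electrophilic formylation of the free phenol. The MOM groups of 16 are removed first (HCl, MeOH, rt) to give 2-(3-methylbut-2-en-1-yl)benzene-1,3-diol F8. Magnesium-mediated ortho-formylation (MgCl2, Et3N, paraformaldehyde, MeCN, reflux) then installs the aldehyde ortho to a phenol; only the two equivalent positions C4/C6 are free, so 19 is formed directly.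

**Further compounds**

F1 | step 10 | (2R,3R)-5-ethynyl-3-(triethylsilyloxy)-2-[2-(triethylsilyloxy)propan-2-yl]-2,3-dihydro-1-benzofuran | C#Cc1ccc2c(c1)[C@@H](O[Si](CC)(CC)CC)[C@H](C(C)(C)O[Si](CC)(CC)CC)O2
F2 | step 10 | 2,4-bis(tert-butyldimethylsilyloxy)-3-(3-methylbut-2-en-1-yl)benzaldehyde | O=Cc1ccc(O[Si](C)(C)C(C)(C)C)c(CC=C(C)C)c1O[Si](C)(C)C(C)(C)C
F3 | step 10 | (E)-alkenyl(chloro)zirconocene derived from F1 | Cl[Zr](/C=C/c1ccc2c(c1)[C@@H](O[Si](CC)(CC)CC)[C@H](C(C)(C)O[Si](CC)(CC)CC)O2)(C1C=CC=C1)C1C=CC=C1
F4 | step 10 | (E)-1-[2,4-bis(tert-butyldimethylsilyloxy)-3-prenylphenyl]-3-[(2R,3R)-bis(triethylsilyl)-protected dihydrobenzofuran-5-yl]prop-2-en-1-ol | CC(C)=CCc1c(O[Si](C)(C)C(C)(C)C)ccc(C(O)/C=C/c2ccc3c(c2)[C@@H](O[Si](CC)(CC)CC)[C@H](C(C)(C)O[Si](CC)(CC)CC)O3)c1O[Si](C)(C)C(C)(C)C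
F5 | step 10 | tetrasilylated paratocarpin G (2',4'-bis-TBS ether and bis-TES ether of the diol) | CC(C)=CCc1c(O[Si](C)(C)C(C)(C)C)ccc(C(=O)/C=C/c2ccc3c(c2)[C@@H](O[Si](CC)(CC)CC)[C@H](C(C)(C)O[Si](CC)(CC)CC)O3)c1O[Si](C)(C)C(C)(C)C
F6 | step 3 | racemic 3-methyl-1-{2-[(triisopropylsilyl)oxy]-5-[(trimethylsilyl)ethynyl]phenyl}but-2-en-1-ol | CC(C)=CC(O)c1cc(C#C[Si](C)(C)C)ccc1O[Si](C(C)C)(C(C)C)C(C)C
F7 | step 3 | (S)-[(2S)-3,3-dimethyloxiran-2-yl]{2-[(triisopropylsilyl)oxy]-5-[(trimethylsilyl)ethynyl]phenyl}methanol (erythro, from the R alcohol) | O[C@H]([C@@H]1OC1(C)C)c1cc(C#C[Si](C)(C)C)ccc1O[Si](C(C)C)(C(C)C)C(C)C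
F8 | step 8 | 2-(3-methylbut-2-en-1-yl)benzene-1,3-diol | CC(C)=CCc1c(O)cccc1O
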